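Colleague, you want a quick number for these four flasks and your hunch is that partner is the lever, so here is what I reckon from one quantity.

in all of them: temperature 90 °C

| flask | substrate | partner | catalyst | remark | time |
|---|---|---|---|---|---|
| zeta | 0.050 M | 0.055 M | 0.83 mM | run made earlier |  |
| theta | 0.050 M | 0.055 M | 0.28 mM | run made earlier |  |
| ash | 0.012 M | 0.0550 M | 0.55 mM |  | 10 min |
| oak | 0.012 M | 0.120 M | 0.55 mM |  | 10 min |
| larch | 0.050 M | 0.120 M | 0.55 mM |  | 10 min |
| birch | 0.050 M | 0.0550 M | 0.55 mM |  | 10 min |

- zeta (time / min: target / %, substrate / %): 0.333: 17.7, 81.8; 1.00: 35.6, 64.1; 1.50: 43.4, 57.0; 2.50: 51.6, 48.7; 4.00: 56.3, 43.4; 5.00: 58.2, 42.0; 6.00: 59.6, 41.0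
- theta (time / min: target / %, substrate / %): 0.833: 15.3, 84.9; 1.50: 23.8, 76.1; 2.50: 33.0, 66.8; 3.00: 36.3, 63.7; 4.00: 41.8, 58.3; 5.00: 44.8, 55.0; 6.00: 47.6, 52.6

(readings scatter by 0.3 percentage points)

- ranking by amount of target, in percent of the substrate charged, from high to low, at 10 min (ash / oak / larch / birch)
- the amount of target, in percent of the substrate charged of the flask you put first, at 10 min
- the amount of target, in percent of the substrate charged of the flask you put last, at 10 min

- what is said of target includes crystals
- crystals is a solid; its amount is given per volume of the solution
- the analysis behind the earlier runs scatters by 0.3 percentage points, standard deviation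
- steps that have been proposed: substrate + partner + catalyst <-> target + catalyst; crystals <-> target

At the last zeta reading, substrate and partner left multiply to 5.17 × 10⁻⁴ M^2, and I take this as the stall product: the value of c_substrate·c_partner at which a flask with crystals standing stops, in effect a solubility product, for dissolved target then sits at saturation and the back step holds steady. Zeta is still creeping, so I expect this reading to err a little high.

Each target made costs one substrate and one partner, so c_partner minus c_substrate keeps its charged value, and setting the product equal to the stall product gives one quadratic per flask. Larch comes to 86.5% and birch to 59.3%, and I expect both to arrive in time, as their catalyst times time exceeds that of zeta at its last reading.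

For ash and oak I name no number: their substrate charge is a quarter of that in larch, so I expect no crystals and the stall product does not apply. I place them between larch and birch, with oak over ash for its larger partner charge, and that placing is a thin call.

The forecast reads larch > oak > ash > birch, with 87.6% first and 60.4% last, and its ground for the crystal flasks is: “After that the reverse rate is fixed”.

The flasks give larch > oak > ash > birch: larch 87.1%, oak 83.2%, ash 67.6%, birch 59.5%.

    substrate + partner + catalyst ⇌ target + catalyst, rate k1*[substrate]*[partner]*[catalyst] forward; the back reaction follows from the equilibrium constant (K = 45.0 /M, k = 240 /M²/s, Ea = 40.0 kJ/mol, ΔH = −1.00 kJ/mol)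
    crystals ⇌ target, rate k2*(cs2 - [target]) while solid is left; crystals form when [target] > cs2 (solubility = 22.0 mM, k = 2.90 /s)
    (constants at 90 °C)

What holds birch at 59.5% is mainly the falling back of target to substrate and partner: with that back step taken away, birch holds 84.2% and the order turns. The substrate and partner left in birch at 10.0 min multiply to 5.10 × 10⁻⁴ M^2, just under the stall product of 5.17 × 10⁻⁴ M^2, with crystals at 15.5%. The neighbour of larch charged with 0.030 M of partner reaches a product of 3.98 × 10⁻⁴ M^2, further below the stall product, and there crystals stand at 0%, with target at 35.4%.

The readings are simulated for an exercise.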